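## Retrosynthetic overview

1. Feature: in the imidazo[1,2-a]pyrazin-3(7H)-one (ring A: N1–C2–C3–N4–C8a; ring B: N4–C5–C6–N7–C8–C8a), the benzyl-bearing C8 (ketone level) and the amidine carbon C8a are both electrophilic carbons. C8a with N1, C2 and C3 is a tyrosine α-isocyano ester, so C8a can be made the donor as an isocyanide carbon.
2. Ring B is opened last at N7: ammonia bridges the C8 and C6 ketones. Ring A is opened at N4–C3: the amidine nitrogen lactamises on the methyl ester.
3. Key disconnections C8–C8a and C8a–N4: Nef isocyanide addition of isocyanide 4 to phenylacetyl chloride 5, then capture of the imidoyl chloride by amino ketone 8. No ring closes, and since C8 enters at the acyl level no redox step is needed.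
4. Isocyanide 4 comes from L-tyrosine methyl ester by N-formylation, O-acetylation and dehydration.
5. Order of ring formation: ring A (step 5), then ring B (step 6).

Key step: step 4

Assumption: the (S) centre taken from L-tyrosine ends as the sp2 carbon C2 of the achiral target, so any erosion in steps 3 to 5 is harmless; compound 10 is drawn without a descriptor because its C5–H is expected to epimerise.

## Route

Step 1
Reactants: 1 L-tyrosine methyl ester
Product: 2 methyl N-formyl-L-tyrosinate
Conditions: HCO2Et (solvent), reflux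
Reagents that add atoms: ethyl formate, CCOC=O
Why: N-formylation by aminolysis of a formate ester; the phenol and the methyl ester do not react under these neutral conditions and the (S) centre is untouched.

Step 2
Reactants: 2 methyl N-formyl-L-tyrosinate
Product: 3 methyl O-acetyl-N-formyl-L-tyrosinate
Conditions: Ac2O, pyridine, CH2Cl2, 0 °C to rt
Reagents that add atoms: acetic anhydride, CC(=O)OC(C)=O
Why: O-acetylation of the phenol, which must be masked before POCl3 is used; the formamide N–H is not acylated under these mild conditions.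

Step 3
Reactants: 3 methyl O-acetyl-N-formyl-L-tyrosinate
Product: 4 methyl (2S)-3-(4-acetoxyphenyl)-2-isocyanopropanoate
Conditions: POCl3, Et3N, CH2Cl2, −20 to 0 °C; cold aq. NaHCO3 quench
Reagents that add atoms: none
Why: Ugi dehydration of a formamide to the isocyanide; the aryl acetate and methyl ester tolerate cold Et3N and a short bicarbonate quench.

Step 4
Reactants: 4 methyl (2S)-3-(4-acetoxyphenyl)-2-isocyanopropanoate; 5 phenylacetyl chloride; 6 2-amino-1-(4-hydroxyphenyl)ethanone hydrochloride
Product: 9 methyl (2S)-3-(4-acetoxyphenyl)-2-[[1-[[2-(4-hydroxyphenyl)-2-oxoethyl]amino]-2-oxo-3-phenylpropylidene]amino]propanoate, via keto imidoyl chloride 7 (not isolated), via free amino ketone 8 (not isolated)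
Conditions: 4 (1.05 equiv), 5 (1.0 equiv), PhMe (2 M), 45 °C, no base; then CH2Cl2/MeCN, −40 °C, 6 (1.0 equiv), 2,6-lutidine (2.1 equiv), −40 to 0 °C
Reagents that add atoms: none
Why: Proposed new method: the formally divalent carbon of isocyanide 4 is acylated by 5 to an N-alkyl nitrilium ion that collapses with chloride to imidoyl chloride 7 (C8–C8a), and amine 8, set free from 6 by 2,6-lutidine, then adds to the imidoyl carbon and expels chloride (C8a–N4). The closest known reaction type is the Nef isocyanide reaction of acyl chlorides with alkyl isocyanides followed by amine capture of the α-keto imidoyl chloride as an α-keto amidine, which has not been shown for an α-isocyano ester combined with an α-amino ketone. No ring is closed and no stereocentre is made; the (S) centre of 4 is only carried along. Nitrogen must attack the imidoyl carbon and not the C8 ketone, which is secured because loss of chloride is irreversible while hemiaminal formation at the ketone is reversible. Closure of 7 to a 2-acyl-5-methoxyoxazole needs deprotonation of the ester α-C–H, so the Nef stage is run without base and the capture uses only a weak, hindered base at −40 °C. Self-condensation of 8 is held back because it is released slowly in the presence of a full equivalent of the much more electrophilic 7.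

Step 5
Reactants: 9 methyl (2S)-3-(4-acetoxyphenyl)-2-[[1-[[2-(4-hydroxyphenyl)-2-oxoethyl]amino]-2-oxo-3-phenylpropylidene]amino]propanoate
Product: 10 5-(4-acetoxybenzyl)-3-[2-(4-hydroxyphenyl)-2-oxoethyl]-2-(2-phenylacetyl)-3,5-dihydro-4H-imidazol-4-one
Conditions: 2-hydroxypyridine (0.2 equiv), MeCN, 50 °C, Ar; crude product taken on under Ar
Reagents that add atoms: none
Why: Intramolecular aminolysis of the methyl ester by amidine nitrogen N4 (5-exo-trig lactamisation, the usual closure of N-(alkoxycarbonylalkyl)amidines to imidazol-4-ones) closes ring A; loss of methanol is irreversible, whereas addition of N1 to the C6 ketone is reversible as long as no acid drives dehydration.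

Step 6
Reactants: 10 5-(4-acetoxybenzyl)-3-[2-(4-hydroxyphenyl)-2-oxoethyl]-2-(2-phenylacetyl)-3,5-dihydro-4H-imidazol-4-one
Product: 12 coelenterazine, via O-acetylcoelenterazine 11 (not isolated)
Conditions: NH4OAc (10 equiv), degassed MeOH, 60 °C, Ar
Reagents that add atoms: ammonium acetate, CC(=O)[O-].[NH4+]
Why: Cyclocondensation of a 1,5-dicarbonyl unit with ammonia, as used to make azolo[1,2-a]pyrazines from N-phenacyl 2-acyl azoles: ammonia condenses with the C8 ketone (activated by the adjacent C8a=N1 bond), N7 then closes on the C6 aryl ketone (6-exo-trig), water is lost and the C2 hydrogen shifts to N7; NH4OAc in methanol should also cleave the aryl acetate by mild methanolysis.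

## Compound list

1 | L-tyrosine methyl ester | COC(=O)[C@@H](N)Cc1ccc(O)cc1 | starting material
2 | methyl N-formyl-L-tyrosinate | COC(=O)[C@@H](NC=O)Cc1ccc(O)cc1 | intermediate
3 | methyl O-acetyl-N-formyl-L-tyrosinate | COC(=O)[C@@H](NC=O)Cc1ccc(OC(C)=O)cc1 | intermediate
4 | methyl (2S)-3-(4-acetoxyphenyl)-2-isocyanopropanoate | [C-]#[N+][C@@H](Cc1ccc(OC(C)=O)cc1)C(=O)OC | intermediate
5 | phenylacetyl chloride | O=C(Cl)Cc1ccccc1 | starting material
6 | 2-amino-1-(4-hydroxyphenyl)ethanone hydrochloride | Cl.NCC(=O)c1ccc(O)cc1 | starting material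
7 | methyl (2S)-3-(4-acetoxyphenyl)-2-[(1-chloro-2-oxo-3-phenylpropylidene)amino]propanoate | COC(=O)[C@H](Cc1ccc(OC(C)=O)cc1)N=C(Cl)C(=O)Cc1ccccc1 | intermediate
8 | 2-amino-1-(4-hydroxyphenyl)ethanone (free base) | NCC(=O)c1ccc(O)cc1 | intermediate
9 | methyl (2S)-3-(4-acetoxyphenyl)-2-[[1-[[2-(4-hydroxyphenyl)-2-oxoethyl]amino]-2-oxo-3-phenylpropylidene]amino]propanoate | COC(=O)[C@H](Cc1ccc(OC(C)=O)cc1)N=C(NCC(=O)c1ccc(O)cc1)C(=O)Cc1ccccc1 | intermediate
10 | 5-(4-acetoxybenzyl)-3-[2-(4-hydroxyphenyl)-2-oxoethyl]-2-(2-phenylacetyl)-3,5-dihydro-4H-imidazol-4-one (C5 configuration not defined) | O=C1C(Cc2ccc(OC(C)=O)cc2)N=C(C(=O)Cc2ccccc2)N1CC(=O)c1ccc(O)cc1 | intermediate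
11 | O-acetylcoelenterazine, 4-[[8-benzyl-6-(4-hydroxyphenyl)-3-oxo-3,7-dihydroimidazo[1,2-a]pyrazin-2-yl]methyl]phenyl acetate | O=c1c(Cc2ccc(OC(C)=O)cc2)nc2c(Cc3ccccc3)[nH]c(-c3ccc(O)cc3)cn1-2 | intermediate
12 | coelenterazine, 8-benzyl-2-(4-hydroxybenzyl)-6-(4-hydroxyphenyl)imidazo[1,2-a]pyrazin-3(7H)-one | O=c1c(Cc2ccc(O)cc2)nc2c(Cc3ccccc3)[nH]c(-c3ccc(O)cc3)cn1-2 | target

## Step count and risks

Total steps: 6. Longest linear sequence: 6 steps (1 to 12).

Steps most likely to fail:

1. Step 4 (proposed new method). What may go wrong: the α-addition of the electron-poor isocyanide may be slow; once base is present the imidoyl chloride may lose HCl and close to an oxazole; or the liberated amino ketone may self-condense before it is captured. Fallback, known chemistry, setting out from 6 and 1 and coming back at 12: the amidine carbon C8a is built as a pyrazine carbon. Salt 6 is acylated with phenylpyruvic acid (EDC·HCl, HOBt, N-methylmorpholine, DMF, 0 °C) to N-[2-(4-hydroxyphenyl)-2-oxoethyl]-2-oxo-3-phenylpropanamide F1. NH4OAc in AcOH/EtOH at 80 °C closes this keto amide to 3-benzyl-5-(4-hydroxyphenyl)pyrazin-2(1H)-one F2. POCl3 at 90 °C without base, where phenols are phosphorylated only slowly, gives 4-(6-benzyl-5-chloropyrazin-2-yl)phenol F3. Palladium-catalysed N-arylation of amino ester 1 (Pd(OAc)2, BINAP, Cs2CO3, MeCN, 60 °C, zerovalent palladium formed in the flask) gives methyl N-[3-benzyl-5-(4-hydroxyphenyl)pyrazin-2-yl]tyrosinate F4. LiOH in aqueous THF gives N-[3-benzyl-5-(4-hydroxyphenyl)pyrazin-2-yl]tyrosine F5, and DCC in pyridine under argon closes ring A by acylation of N4 to give 12.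

2. Step 5. What may go wrong: cyclisation in the wrong direction (N1 onto the C6 ketone, then dehydration to an imidazole), aldol-type condensation of the acidic methylene groups, or autoxidation of the C5–H imidazolone. Fallback, setting out from 9 and coming back at 12: the ring order is inverted. NH4OAc in AcOH at 70 °C closes ring B first, giving the air-stable aminopyrazine methyl (2S)-3-(4-acetoxyphenyl)-2-[[3-benzyl-5-(4-hydroxyphenyl)pyrazin-2-yl]amino]propanoate F6. LiOH in aqueous THF cleaves the methyl ester and the acetate to N-[3-benzyl-5-(4-hydroxyphenyl)pyrazin-2-yl]tyrosine F5, and DCC in pyridine under argon closes ring A to 12.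

3. Step 6. What may go wrong: oxidative degradation of the electron-rich imidazopyrazinone in the ammonia buffer and on isolation, slow dehydration at the deactivated aryl ketone, or incomplete acetate cleavage. Fallback, setting out from 10 and coming back at 12: ring closure and deprotection are separated and the product is handled as a stable enol acetate. NH4OAc in AcOH at 80 °C closes ring B with the acetate intact (compound 11). Without isolation, Ac2O and pyridine convert 11 into 4-[[3-acetoxy-6-(4-acetoxyphenyl)-8-benzylimidazo[1,2-a]pyrazin-2-yl]methyl]phenyl acetate F7, a fully aromatic triacetate that can be chromatographed in air. HCl in degassed EtOH at 50 °C then cleaves the three acetates to 12.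

## Further compounds

F1 | step 4 | N-[2-(4-hydroxyphenyl)-2-oxoethyl]-2-oxo-3-phenylpropanamide | O=C(Cc1ccccc1)C(=O)NCC(=O)c1ccc(O)cc1
F2 | step 4 | 3-benzyl-5-(4-hydroxyphenyl)pyrazin-2(1H)-one | O=c1[nH]cc(-c2ccc(O)cc2)nc1Cc1ccccc1
F3 | step 4 | 4-(6-benzyl-5-chloropyrazin-2-yl)phenol | Oc1ccc(-c2cnc(Cl)c(Cc3ccccc3)n2)cc1
F4 | step 4 | methyl N-[3-benzyl-5-(4-hydroxyphenyl)pyrazin-2-yl]tyrosinate (α-carbon configuration not controlled) | COC(=O)C(Cc1ccc(O)cc1)Nc1ncc(-c2ccc(O)cc2)nc1Cc1ccccc1
F5 | step 4 | N-[3-benzyl-5-(4-hydroxyphenyl)pyrazin-2-yl]tyrosine (α-carbon configuration not controlled) | OC(=O)C(Cc1ccc(O)cc1)Nc1ncc(-c2ccc(O)cc2)nc1Cc1ccccc1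
F6 | step 5 | methyl (2S)-3-(4-acetoxyphenyl)-2-[[3-benzyl-5-(4-hydroxyphenyl)pyrazin-2-yl]amino]propanoate | COC(=O)[C@H](Cc1ccc(OC(C)=O)cc1)Nc1ncc(-c2ccc(O)cc2)nc1Cc1ccccc1
F7 | step 6 | 4-[[3-acetoxy-6-(4-acetoxyphenyl)-8-benzylimidazo[1,2-a]pyrazin-2-yl]methyl]phenyl acetate | CC(=O)Oc1ccc(Cc2nc3c(Cc4ccccc4)nc(-c4ccc(OC(C)=O)cc4)cn3c2OC(C)=O)cc1
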